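**Strategy.** The symmetric diarylmethane is cut twice on one inner ring (ring B): at the bond from C1 to the bridging carbon C7, and at the central CH2–CH2 bond of its arylethyl chain. C7 and the benzylic chain carbon sit on adjacent ring carbons (C1 and C2 of ring B, with OMe on C6), so both can be stored as the C=O and CH2 of a benzocyclobutenone. In one operation the aryllithium carrying the complete other half (ring A and its chain) adds to that strained ketone, the alkoxide opens the four-membered ring to a dienolate, and a vanillyl bromide alkylates its CH2 terminus. The precursor is an aryl bromide flanked by OMe and the arylethyl chain.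

Key step: step 9

Remark (assumption): the target has no stereocentre and no alkene, so only regiochemistry has to be controlled; rings A and B are the two equivalent inner rings, numbered C1 (bridge), C2 (chain), C4 (OH), C6 (OMe), and C7 is the bridging methylene; the outer phenols are carried as benzyl ethers and the inner phenols as triisopropylsilyl ethers; 3-hydroxy-5-methoxybenzaldehyde is taken to be a commercial compound.

**Step 1**
Reactants: 1 3-fluoro-5-methoxyphenol
Product: 2 1-fluoro-3-methoxy-5-(triisopropylsilyloxy)benzene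
Conditions: TIPSCl, imidazole, DMF, rt
Reagents that add atoms: chlorotriisopropylsilane, CC(C)[Si](Cl)(C(C)C)C(C)C
Why: Imidazole-promoted O-silylation of the phenol (standard silyl ether formation); the bulky, weakly coordinating silyloxy group should survive organolithium reagents and should not direct metalation to its own ortho positions.

**Step 2**
Reactants: 2 1-fluoro-3-methoxy-5-(triisopropylsilyloxy)benzene; 3 1,1-diethoxyethene
Product: 7 5-methoxy-3-(triisopropylsilyloxy)bicyclo[4.2.0]octa-1,3,5-trien-7-one, via aryllithium 4 (not isolated), via aryne 5 (not isolated), via diethyl acetal 6 (not isolated)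
Conditions: n-BuLi, THF, −78 °C; 3 (5 equiv), −78 °C → rt; then 1 M HCl, THF, rt
Reagents that add atoms: water, O
Why: Fluorine and OMe jointly acidify the C–H between them, so directed ortho-lithiation and LiF loss should give a single 3-methoxyaryne, which takes the nucleophilic CH2 of the ketene acetal at the carbon remote from OMe in a polar [2+2] cycloaddition, placing the acetal carbon next to OMe before mild acetal hydrolysis releases the ketone.

**Step 3**
Reactants: 8 3-hydroxy-5-methoxybenzaldehyde
Product: 9 3-methoxy-5-(triisopropylsilyloxy)benzaldehyde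
Conditions: TIPSCl, imidazole, DMF, rt
Reagents that add atoms: chlorotriisopropylsilane, CC(C)[Si](Cl)(C(C)C)C(C)C
Why: Imidazole-promoted O-silylation of the phenol; the aldehyde is not affected under these conditions.

**Step 4**
Reactants: 9 3-methoxy-5-(triisopropylsilyloxy)benzaldehyde
Product: 13 2-bromo-3-methoxy-5-(triisopropylsilyloxy)benzaldehyde, via lithium amino alkoxide 10 (not isolated), via ortho-lithiated amino alkoxide 11 (not isolated), via brominated amino alkoxide 12 (not isolated)
Conditions: LiN(Me)CH2CH2NMe2 (from MeNHCH2CH2NMe2 and n-BuLi), THF, −20 °C; n-BuLi (3 equiv), −20 °C; BrCl2C–CCl2Br (excess), −78 °C → rt; then H2O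
Reagents that add atoms: 1,2-dibromo-1,1,2,2-tetrachloroethane, BrC(Cl)(Cl)C(Cl)(Cl)Br
Why: Directed ortho-metalation of an aldehyde masked in situ as its lithium α-amino alkoxide; the chelating amino alkoxide and OMe should jointly direct n-BuLi to the carbon between them, the bulky silyloxy group being no director, and bromine transfer to the aryllithium followed by aqueous collapse of the hemiaminal returns the aldehyde with Br next to OMe.

**Step 5**
Reactants: 14 4-(benzyloxy)-3-methoxybenzyl alcohol
Product: 15 4-(benzyloxy)-3-methoxybenzyl bromide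
Conditions: PBr3, Et2O, 0 °C
Reagents that add atoms: phosphorus tribromide, BrP(Br)Br
Why: Bromination of an activated benzylic alcohol through a bromophosphite and bromide displacement; the reactive bromide is taken directly into step 6 and is freshly prepared for step 9.

**Step 6**
Reactants: 15 4-(benzyloxy)-3-methoxybenzyl bromide
Product: 16 [4-(benzyloxy)-3-methoxybenzyl]triphenylphosphonium bromide
Conditions: PPh3, toluene, reflux
Reagents that add atoms: triphenylphosphine, c1ccc(cc1)P(c1ccccc1)c1ccccc1
Why: SN2 quaternisation of triphenylphosphine by the benzylic bromide; the salt should precipitate from toluene and is collected by filtration.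

**Step 7**
Reactants: 16 [4-(benzyloxy)-3-methoxybenzyl]triphenylphosphonium bromide; 13 2-bromo-3-methoxy-5-(triisopropylsilyloxy)benzaldehyde
Product: 18 2-bromo-1-methoxy-3-{2-[4-(benzyloxy)-3-methoxyphenyl]ethenyl}-5-(triisopropylsilyloxy)benzene (mixture of E and Z isomers), via phosphonium ylide 17 (not isolated)
Conditions: 16, NaN(SiMe3)2, THF, 0 °C; then 13, 0 °C → rt
Reagents that add atoms: none
Why: Wittig olefination of a semi-stabilised benzylic ylide with the aryl aldehyde; the non-nucleophilic amide base spares the aryl silyl ether and the C–Br bond, and the alkene geometry is irrelevant because the double bond is saturated in the next step.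

**Step 8**
Reactants: 18 2-bromo-1-methoxy-3-{2-[4-(benzyloxy)-3-methoxyphenyl]ethenyl}-5-(triisopropylsilyloxy)benzene
Product: 19 2-bromo-1-methoxy-3-{2-[4-(benzyloxy)-3-methoxyphenyl]ethyl}-5-(triisopropylsilyloxy)benzene
Conditions: TsNHNH2 (excess), NaOAc, DME/H2O, reflux
Reagents that add atoms: none
Why: Diimide reduction; diazene released from the sulfonyl hydrazide transfers two hydrogens to the stilbene C=C in a concerted step and should leave the aryl C–Br bond and the benzyl ether intact, which catalytic hydrogenation would put at risk.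

**Step 9**
Reactants: 19 2-bromo-1-methoxy-3-{2-[4-(benzyloxy)-3-methoxyphenyl]ethyl}-5-(triisopropylsilyloxy)benzene; 7 5-methoxy-3-(triisopropylsilyloxy)bicyclo[4.2.0]octa-1,3,5-trien-7-one; 15 4-(benzyloxy)-3-methoxybenzyl bromide
Product: 23 bis{2-methoxy-6-[2-(4-benzyloxy-3-methoxyphenyl)ethyl]-4-(triisopropylsilyloxy)phenyl}methanone, via aryllithium 20 (not isolated), via lithium benzocyclobutenoxide 21 (not isolated), via dienolate 22 (not isolated)
Conditions: 19, t-BuLi (2 equiv), THF, −78 °C; 7, −78 °C; then 15, −78 °C → rt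
Reagents that add atoms: none
Why: Bromine–lithium exchange with two equivalents of t-BuLi (the second destroys t-BuBr, so no competing alkyl halide remains) gives aryllithium 20, which adds to the strained carbonyl of 7; the resulting benzocyclobutenoxide 21 undergoes oxyanion-accelerated conrotatory four-electron ring opening with O outward to the ortho-quinodimethane enolate 22, whose exocyclic CH2 is benzylated by 15 with recovery of aromaticity. The closest known reaction types are organolithium addition to benzocyclobutenones with alkoxide-triggered electrocyclic opening and capture of the resulting ortho-toluoyl-type anion by carbon electrophiles, and the benzylic alkylation of laterally lithiated ortho-alkylaryl carbonyl compounds. No ring is closed (one four-membered ring is opened) and no stereocentre is formed; the carbinol centre of 21 and the enolate geometry of 22 are transient. Three selectivities are needed: 1,2-addition over enolisation (an enolate of 7 would be an antiaromatic benzocyclobutadiene), cleavage of the C(O)–CH2 bond over the C(O)–aryl bond (the pericyclic path leads to a delocalised benzylic anion), and C- over O-alkylation (only C-alkylation restores the benzene ring). Regiochemistry on ring B is not at stake, because the aryne cycloaddition of step 2 has already placed the carbonyl next to OMe.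

**Step 10**
Reactants: 23 bis{2-methoxy-6-[2-(4-benzyloxy-3-methoxyphenyl)ethyl]-4-(triisopropylsilyloxy)phenyl}methanone
Product: 24 bis{2-methoxy-6-[2-(4-benzyloxy-3-methoxyphenyl)ethyl]-4-(triisopropylsilyloxy)phenyl}methanol
Conditions: LiAlH4, THF, reflux
Reagents that add atoms: none
Why: Nucleophilic hydride reduction; the small AlH4− ion should reach the carbonyl of the twisted tetra-ortho-substituted benzophenone on heating, while benzyl, methyl and triisopropylsilyl ethers are inert to it (the acid-sensitive carbinol is carried on without chromatography).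

**Step 11**
Reactants: 24 bis{2-methoxy-6-[2-(4-benzyloxy-3-methoxyphenyl)ethyl]-4-(triisopropylsilyloxy)phenyl}methanol
Product: 25 bis{2-methoxy-6-[2-(4-benzyloxy-3-methoxyphenyl)ethyl]-4-(triisopropylsilyloxy)phenyl}methane
Conditions: Et3SiH (excess), TFA, CH2Cl2, −20 → 0 °C
Reagents that add atoms: none
Why: Ionic hydrogenation; TFA ionises the carbinol to a diarylmethyl cation stabilised by four ortho/para oxygen donors, and excess Et3SiH at low temperature should transfer hydride to it before the tethered outer rings can attack in a Friedel–Crafts sense.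

**Step 12**
Reactants: 25 bis{2-methoxy-6-[2-(4-benzyloxy-3-methoxyphenyl)ethyl]-4-(triisopropylsilyloxy)phenyl}methane
Product: 26 bis{2-[2-(4-benzyloxy-3-methoxyphenyl)ethyl]-4-hydroxy-6-methoxyphenyl}methane
Conditions: Bu4NF, AcOH, THF, 0 °C
Reagents that add atoms: none
Why: Fluoride-induced cleavage of the two aryl silyl ethers, driven by Si–F bond formation, with AcOH buffering the liberated phenoxides; the benzyl ethers are untouched.

**Step 13**
Reactants: 26 bis{2-[2-(4-benzyloxy-3-methoxyphenyl)ethyl]-4-hydroxy-6-methoxyphenyl}methane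
Product: 27 4,4′-methylenebis{3-[2-(4-hydroxy-3-methoxyphenyl)ethyl]-5-methoxyphenol} (CNP0079383.0)
Conditions: H2 (1 atm), 10% Pd/C, EtOAc/MeOH, rt
Reagents that add atoms: none
Why: Heterogeneous hydrogenolysis of the two benzyl aryl ethers; the diarylmethane and bibenzyl C–C bonds and the methyl ethers are stable under these conditions.

**Compound list**

1 | 3-fluoro-5-methoxyphenol | COc1cc(O)cc(F)c1 | starting material
2 | 1-fluoro-3-methoxy-5-(triisopropylsilyloxy)benzene | COc1cc(O[Si](C(C)C)(C(C)C)C(C)C)cc(F)c1 | intermediate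
3 | 1,1-diethoxyethene | C=C(OCC)OCC | starting material
4 | [2-fluoro-6-methoxy-4-(triisopropylsilyloxy)phenyl]lithium | COc1cc(O[Si](C(C)C)(C(C)C)C(C)C)cc(F)c1[Li] | intermediate
5 | 3-methoxy-5-(triisopropylsilyloxy)benzyne (1,2-didehydro arene, triple bond between the former C–F and C–Li carbons) | COC1=CC(O[Si](C(C)C)(C(C)C)C(C)C)=CC#C1 | intermediate
6 | 7,7-diethoxy-5-methoxy-3-(triisopropylsilyloxy)bicyclo[4.2.0]octa-1,3,5-triene | CCOC1(OCC)Cc2cc(O[Si](C(C)C)(C(C)C)C(C)C)cc(OC)c21 | intermediate
7 | 5-methoxy-3-(triisopropylsilyloxy)bicyclo[4.2.0]octa-1,3,5-trien-7-one | O=C1Cc2cc(O[Si](C(C)C)(C(C)C)C(C)C)cc(OC)c21 | intermediate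
8 | 3-hydroxy-5-methoxybenzaldehyde | COc1cc(O)cc(C=O)c1 | starting material
9 | 3-methoxy-5-(triisopropylsilyloxy)benzaldehyde | COc1cc(O[Si](C(C)C)(C(C)C)C(C)C)cc(C=O)c1 | intermediate
10 | lithium {[2-(dimethylamino)ethyl](methyl)amino}[3-methoxy-5-(triisopropylsilyloxy)phenyl]methanolate, racemic | [Li]OC(N(C)CCN(C)C)c1cc(OC)cc(O[Si](C(C)C)(C(C)C)C(C)C)c1 | intermediate
11 | lithium {[2-(dimethylamino)ethyl](methyl)amino}[2-lithio-3-methoxy-5-(triisopropylsilyloxy)phenyl]methanolate, racemic | [Li]OC(N(C)CCN(C)C)c1cc(O[Si](C(C)C)(C(C)C)C(C)C)cc(OC)c1[Li] | intermediate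
12 | lithium [2-bromo-3-methoxy-5-(triisopropylsilyloxy)phenyl]{[2-(dimethylamino)ethyl](methyl)amino}methanolate, racemic | [Li]OC(N(C)CCN(C)C)c1cc(O[Si](C(C)C)(C(C)C)C(C)C)cc(OC)c1Br | intermediate
13 | 2-bromo-3-methoxy-5-(triisopropylsilyloxy)benzaldehyde | O=Cc1cc(O[Si](C(C)C)(C(C)C)C(C)C)cc(OC)c1Br | intermediate
14 | 4-(benzyloxy)-3-methoxybenzyl alcohol | COc1cc(CO)ccc1OCc1ccccc1 | starting material
15 | 4-(benzyloxy)-3-methoxybenzyl bromide | COc1cc(CBr)ccc1OCc1ccccc1 | intermediate
16 | [4-(benzyloxy)-3-methoxybenzyl]triphenylphosphonium bromide | COc1cc(C[P+](c2ccccc2)(c2ccccc2)c2ccccc2)ccc1OCc1ccccc1.[Br-] | intermediate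
17 | [4-(benzyloxy)-3-methoxybenzylidene]triphenylphosphorane | COc1cc(C=P(c2ccccc2)(c2ccccc2)c2ccccc2)ccc1OCc1ccccc1 | intermediate
18 | 2-bromo-1-methoxy-3-{2-[4-(benzyloxy)-3-methoxyphenyl]ethenyl}-5-(triisopropylsilyloxy)benzene, mixture of (E) and (Z) isomers | COc1cc(O[Si](C(C)C)(C(C)C)C(C)C)cc(C=Cc2ccc(OCc3ccccc3)c(OC)c2)c1Br | intermediate
19 | 2-bromo-1-methoxy-3-{2-[4-(benzyloxy)-3-methoxyphenyl]ethyl}-5-(triisopropylsilyloxy)benzene | COc1cc(O[Si](C(C)C)(C(C)C)C(C)C)cc(CCc2ccc(OCc3ccccc3)c(OC)c2)c1Br | intermediate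
20 | (2-{2-[4-(benzyloxy)-3-methoxyphenyl]ethyl}-6-methoxy-4-(triisopropylsilyloxy)phenyl)lithium | COc1cc(O[Si](C(C)C)(C(C)C)C(C)C)cc(CCc2ccc(OCc3ccccc3)c(OC)c2)c1[Li] | intermediate
21 | lithium 7-aryl-5-methoxy-3-(triisopropylsilyloxy)bicyclo[4.2.0]octa-1,3,5-trien-7-olate, aryl = the ring of 20, racemic | [Li]OC1(Cc2cc(O[Si](C(C)C)(C(C)C)C(C)C)cc(OC)c21)c1c(OC)cc(O[Si](C(C)C)(C(C)C)C(C)C)cc1CCc1ccc(OCc2ccccc2)c(OC)c1 | intermediate
22 | lithium ortho-quinodimethane enolate (dienolate of the ortho-methyl diaryl ketone, O outward, exocyclic CH2 on the neighbouring ring carbon) | [Li]O/C(=C1/C(=C)C=C(O[Si](C(C)C)(C(C)C)C(C)C)C=C1OC)c1c(OC)cc(O[Si](C(C)C)(C(C)C)C(C)C)cc1CCc1ccc(OCc2ccccc2)c(OC)c1 | intermediate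
23 | bis{2-methoxy-6-[2-(4-benzyloxy-3-methoxyphenyl)ethyl]-4-(triisopropylsilyloxy)phenyl}methanone | O=C(c1c(OC)cc(O[Si](C(C)C)(C(C)C)C(C)C)cc1CCc1ccc(OCc2ccccc2)c(OC)c1)c1c(OC)cc(O[Si](C(C)C)(C(C)C)C(C)C)cc1CCc1ccc(OCc2ccccc2)c(OC)c1 | intermediate
24 | bis{2-methoxy-6-[2-(4-benzyloxy-3-methoxyphenyl)ethyl]-4-(triisopropylsilyloxy)phenyl}methanol (achiral) | OC(c1c(OC)cc(O[Si](C(C)C)(C(C)C)C(C)C)cc1CCc1ccc(OCc2ccccc2)c(OC)c1)c1c(OC)cc(O[Si](C(C)C)(C(C)C)C(C)C)cc1CCc1ccc(OCc2ccccc2)c(OC)c1 | intermediate
25 | bis{2-methoxy-6-[2-(4-benzyloxy-3-methoxyphenyl)ethyl]-4-(triisopropylsilyloxy)phenyl}methane | COc1cc(O[Si](C(C)C)(C(C)C)C(C)C)cc(CCc2ccc(OCc3ccccc3)c(OC)c2)c1Cc1c(OC)cc(O[Si](C(C)C)(C(C)C)C(C)C)cc1CCc1ccc(OCc2ccccc2)c(OC)c1 | intermediate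
26 | bis{2-[2-(4-benzyloxy-3-methoxyphenyl)ethyl]-4-hydroxy-6-methoxyphenyl}methane | COc1cc(O)cc(CCc2ccc(OCc3ccccc3)c(OC)c2)c1Cc1c(OC)cc(O)cc1CCc1ccc(OCc2ccccc2)c(OC)c1 | intermediate
27 | 4,4′-methylenebis{3-[2-(4-hydroxy-3-methoxyphenyl)ethyl]-5-methoxyphenol}, CNP0079383.0 | COc1cc(CCc2cc(O)cc(OC)c2Cc2c(CCc3ccc(O)c(OC)c3)cc(O)cc2OC)ccc1O | target

**Totals**

Total step count: 13. Longest linear sequence: 9 steps (steps 3, 4, 7, 8, 9, 10, 11, 12, 13, from 3-hydroxy-5-methoxybenzaldehyde 8; the branch from alcohol 14 through steps 5 and 6 is equally long).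

**Steps most likely to fail**

1. Step 9 (key step). What may go wrong: the doubly ortho-substituted aryllithium may add too slowly and be quenched instead. The four-membered ring may open by aryl–carbonyl bond cleavage and not by the pericyclic path. The dienolate may be protonated or may self-condense before it is alkylated. The benzylic bromide may be lost by electron-transfer homocoupling. Fallback (sets out from 19, returns at 24): bromide 19 is lithiated as in step 9 (20) and formylated with DMF to give 2-{2-[4-(benzyloxy)-3-methoxyphenyl]ethyl}-6-methoxy-4-(triisopropylsilyloxy)benzaldehyde F1. A second portion of 20 is then added to F1 (THF, −78 °C → 0 °C), which should give carbinol 24 directly. The route resumes at step 11; compounds 7, 15 (for this step) and 23 and step 10 are bypassed.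

2. Step 4. What may go wrong: metalation may stall or take place at a ring position next to the silyloxy group, excess n-BuLi may consume the bromine donor before the hindered aryllithium does, and the masked aldehyde may be attacked by butyl. Fallback (sets out from 2, returns at 19): the bromide is built on the aryne of step 2 instead of on the aldehyde. Homovanillyl alcohol F2 is benzylated at the phenol (BnBr, K2CO3, acetone, reflux) to 2-[4-(benzyloxy)-3-methoxyphenyl]ethanol F3. An Appel reaction (CBr4, PPh3, CH2Cl2) converts it to 1-(benzyloxy)-4-(2-bromoethyl)-2-methoxybenzene F4, which with Mg in THF forms {2-[4-(benzyloxy)-3-methoxyphenyl]ethyl}magnesium bromide F5. Fluoroarene 2 is lithiated with n-BuLi at −78 °C and transferred into an excess of F5 at 0 °C. Aryne 5, released on warming, should take the alkyl group at the carbon remote from OMe (aryne carbomagnesiation) and leave (2-{2-[4-(benzyloxy)-3-methoxyphenyl]ethyl}-6-methoxy-4-(triisopropylsilyloxy)phenyl)magnesium bromide F6, which BrCl2C–CCl2Br brominates at 0 °C to 19. Compounds 8 to 13 and 16 to 18 and steps 3, 4, 6, 7 and 8 are bypassed.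

3. Step 2. What may go wrong: the aryne may be consumed by its own aryllithium precursor before it meets the ketene acetal, and lithiation next to the silyloxy group would erode regiocontrol. Fallback (sets out from 2, returns at 7): lithium ethenolate F7 is made beforehand by cleavage of THF with n-BuLi at rt. Fluoroarene 2 is lithiated as before, and the aryne 5 released on warming is intercepted by F7. This anionic stepwise [2+2] (enolate carbon to the aryne carbon remote from OMe, aryl anion onto the aldehyde carbon) should give racemic 5-methoxy-3-(triisopropylsilyloxy)bicyclo[4.2.0]octa-1,3,5-trien-7-ol F8. Oxidation with Dess–Martin periodinane (CH2Cl2, rt) then gives 7.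

**Further compounds**

F1 | step 9 | 2-{2-[4-(benzyloxy)-3-methoxyphenyl]ethyl}-6-methoxy-4-(triisopropylsilyloxy)benzaldehyde | COc1cc(O[Si](C(C)C)(C(C)C)C(C)C)cc(CCc2ccc(OCc3ccccc3)c(OC)c2)c1C=O
F2 | step 4 | homovanillyl alcohol | COc1cc(CCO)ccc1O
F3 | step 4 | 2-[4-(benzyloxy)-3-methoxyphenyl]ethanol | COc1cc(CCO)ccc1OCc1ccccc1
F4 | step 4 | 1-(benzyloxy)-4-(2-bromoethyl)-2-methoxybenzene | COc1cc(CCBr)ccc1OCc1ccccc1
F5 | step 4 | {2-[4-(benzyloxy)-3-methoxyphenyl]ethyl}magnesium bromide | COc1cc(CC[Mg]Br)ccc1OCc1ccccc1
F6 | step 4 | (2-{2-[4-(benzyloxy)-3-methoxyphenyl]ethyl}-6-methoxy-4-(triisopropylsilyloxy)phenyl)magnesium bromide | COc1cc(O[Si](C(C)C)(C(C)C)C(C)C)cc(CCc2ccc(OCc3ccccc3)c(OC)c2)c1[Mg]Br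
F7 | step 2 | lithium ethenolate | [Li]OC=C
F8 | step 2 | 5-methoxy-3-(triisopropylsilyloxy)bicyclo[4.2.0]octa-1,3,5-trien-7-ol, racemic | OC1Cc2cc(O[Si](C(C)C)(C(C)C)C(C)C)cc(OC)c21
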